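The route rests on cutting ring C of the flavanone at C3–C4 and O1–C2. Because ring C is fused to the phloroglucinol ring A, the O1–C8a–C4a–C4 fragment can arrive as a 5,7-dioxygenated o-quinone methide, and C2–C3 as an E-stilbene whose 4-hydroxyphenyl group (the later C2 aryl) makes the carbon that becomes C3 nucleophilic. A single chiral-acid-catalysed oxa-[4+2] addition should form both bonds, close ring C and set C2 and C3 (2R,3S, trans) at the flavan level; C4 is oxidised afterwards. The precursors are a benzyl-protected salicyl alcohol and a 4-hydroxystilbene that already carries the complete tri-O-benzyl flavone unit.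

Key step: step 8

Remarks on the chemistry:
- The target is the 2,3-trans (2R,3S) flavanone; flavonoid numbering (O1, C2, C3, C4, C4a–C8a) is used for the new heterocycle.
- The sense of induction of the phosphoric acid with this substrate pair cannot be predicted with confidence. (R)-TRIP (3,3'-bis(2,4,6-triisopropylphenyl)-BINOL hydrogen phosphate) is written; the antipode would be used if a first run shows that it leads to the (2R,3S) series.
- All six spectator oxygens are benzyl ethers, so one hydrogenolysis ends the route. Salicyl alcohol 12 is made just before use and fed slowly into the key step, because its own phloroglucinol ring is a nucleophile toward the methide.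

Step 1
Reactants: 1 3-bromo-4-hydroxybenzaldehyde
Product: 2 4-(benzyloxy)-3-bromobenzaldehyde
Conditions: BnBr, K2CO3, DMF, rt
Reagents that add atoms: benzyl bromide, BrCc1ccccc1
Why: Williamson ether synthesis: the phenoxide formed with carbonate displaces bromide from benzyl bromide (SN2) while the aldehyde stays untouched.

Step 2
Reactants: 3 2',4',6'-trihydroxyacetophenone
Product: 4 1-[2,4-bis(benzyloxy)-6-hydroxyphenyl]ethan-1-one
Conditions: BnBr (2.1 equiv), K2CO3, DMF, rt
Reagents that add atoms: benzyl bromide, BrCc1ccccc1
Why: Williamson ether synthesis that stops after two alkylations, because the third hydroxyl is held in a strong hydrogen bond to the ketone carbonyl; this selective dibenzylation of phloroacetophenone is standard.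

Step 3
Reactants: 2 4-(benzyloxy)-3-bromobenzaldehyde; 4 1-[2,4-bis(benzyloxy)-6-hydroxyphenyl]ethan-1-one
Product: 5 (E)-1-[2,4-bis(benzyloxy)-6-hydroxyphenyl]-3-[4-(benzyloxy)-3-bromophenyl]prop-2-en-1-one
Conditions: KOH, EtOH/THF, rt
Reagents that add atoms: none
Why: Claisen–Schmidt condensation: the ketone enolate adds to the non-enolisable aldehyde and E1cB loss of water gives the E-enone; benzyl ethers and the aryl bromide are stable to hydroxide.

Step 4
Reactants: 5 (E)-2'-hydroxychalcone
Product: 6 5,7-bis(benzyloxy)-2-[4-(benzyloxy)-3-bromophenyl]-4H-chromen-4-one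
Conditions: I2 (10 mol%), DMSO, 120 °C
Reagents that add atoms: none
Why: Iodine-catalysed oxidative cyclisation of a 2'-hydroxychalcone to the flavone with DMSO as terminal oxidant, a standard flavone synthesis that should leave the aryl bromide and the aryl benzyl ethers in place.

Step 5
Reactants: 6 3'-bromo-4',5,7-tris(benzyloxy)flavone; 7 4-acetoxystyrene
Product: 9 (E)-4-hydroxystilbene carrying the tri-O-benzyl flavone unit, via acetoxystilbene 8 (not isolated)
Conditions: Pd(OAc)2 (5 mol%), P(o-tol)3, Et3N, DMF, 100 °C; then K2CO3, MeOH, rt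
Reagents that add atoms: none
Why: Mizoroki–Heck reaction: oxidative addition into the C–Br bond, syn insertion at the unsubstituted styrene terminus and syn β-hydride elimination give the E-stilbene, and carbonate-catalysed methanolysis in the same flask then frees only the aryl acetate.

Step 6
Reactants: 10 2,4,6-trihydroxybenzaldehyde
Product: 11 2,4-bis(benzyloxy)-6-hydroxybenzaldehyde
Conditions: BnBr (2.0 equiv), K2CO3, DMF, 0 °C to rt
Reagents that add atoms: benzyl bromide, BrCc1ccccc1
Why: Williamson ether synthesis; as for 4, the hydroxyl chelated to the formyl group is the least nucleophilic and should remain free when two equivalents of benzyl bromide are used.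

Step 7
Reactants: 11 2,4-bis(benzyloxy)-6-hydroxybenzaldehyde
Product: 12 3,5-bis(benzyloxy)-2-(hydroxymethyl)phenol
Conditions: NaBH4, THF/MeOH, 0 °C; pH 7 work-up, used at once
Reagents that add atoms: none
Why: Borohydride reduction of the aldehyde to the primary benzylic alcohol; low temperature and a neutral work-up avoid premature ionisation of this electron-rich salicyl alcohol.

Step 8
Reactants: 9 (E)-4-hydroxystilbene carrying the tri-O-benzyl flavone unit (1.3 equiv); 12 3,5-bis(benzyloxy)-2-(hydroxymethyl)phenol (added over several hours)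
Product: 14 (2R,3S)-2,3-trans-2,3-diarylflavan bearing a free 4'-hydroxyl, via o-quinone methide 13 (not isolated)
Conditions: (R)-TRIP (10 mol%), 5 Å MS, CH2Cl2, 0 °C
Reagents that add atoms: none
Why: Proposed new method: the phosphoric acid dehydrates 12 to o-quinone methide 13 and holds it, through its P–OH and P=O groups, next to the stilbene whose 4-OH is hydrogen-bonded to the same phosphate; the alkene carbon bearing the flavone-substituted ring then adds to the exocyclic CH2 of 13 (C3–C4) while the methide oxygen captures the benzylic carbon next to the hydroxyphenyl ring (O1–C2), rearomatising ring A. The closest known reaction type is the chiral phosphoric acid-catalysed oxa-[4+2] cycloaddition of in situ o-quinone methides with hydroxystyrenes to 2-arylchromans; new here are a methide without a substituent on its exocyclic carbon and a 1,2-diaryl alkene as the 2π partner. The pyran ring closes as the six-membered ring of an inverse-electron-demand hetero-Diels–Alder addition, concerted but asynchronous, with C–C bond formation running ahead of C–O bond formation. C3 is fixed by the alkene face that the catalyst-bound methide reaches, which the chiral phosphate pocket anchored on the stilbene phenol should decide; C2 follows from suprafacial addition to the E alkene, so the two aryl groups end up trans (both equatorial), and a reversible opening of the p-hydroxybenzylic C2–O1 bond could only return this more stable isomer. The step needs regioselectivity, secured by the free para-OH, a much stronger donor than the ortho-benzyloxy group of the other ring, whose lone pair is drawn toward the para-chromone; facial selectivity, resting on the catalyst at a temperature where the uncatalysed pathway should be slow; and cross-reaction over self-reaction of the methide, favoured by feeding 12 slowly into an excess of 9.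

Step 9
Reactants: 14 (2R,3S)-flavan bearing a free 4'-hydroxyl
Product: 15 (2R,3S)-hexa-O-benzyl flavan
Conditions: BnBr, K2CO3, DMF, rt
Reagents that add atoms: benzyl bromide, BrCc1ccccc1
Why: Williamson ether synthesis on the only free phenol; neither flavan stereocentre is acidic, so carbonate in DMF should not disturb them.

Step 10
Reactants: 15 (2R,3S)-hexa-O-benzyl flavan
Product: 16 hexa-O-benzyl flavan-4-ol (C2 and C3 as in 15, C4 either epimer)
Conditions: DDQ (1.5 equiv), CH2Cl2/pH 7 aqueous buffer, 0 °C; crude product carried on
Reagents that add atoms: water, O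
Why: Benzylic oxidation by hydride abstraction: DDQ takes hydride from C4, whose cation is stabilised by O1 and the 5- and 7-benzyloxy groups, and buffered water traps it, as in the known C4 oxidation of per-benzylated 5,7-dioxygenated flavans; C2 and C3 are not involved and the new C4 centre disappears in step 11.

Step 11
Reactants: 16 hexa-O-benzyl flavan-4-ol
Product: 17 (2R,3S)-hexa-O-benzyl flavanone
Conditions: Dess–Martin periodinane, pyridine, CH2Cl2, 0 °C to rt
Reagents that add atoms: none
Why: Dess–Martin oxidation of the secondary benzylic alcohol to the aryl ketone under pyridine-buffered conditions; C3, now α to the ketone, already holds the thermodynamically preferred trans arrangement relative to C2, so enolisation could not change it.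

Step 12
Reactants: 17 (2R,3S)-hexa-O-benzyl flavanone
Product: 18 CNP0324936.1, (2R,3S)-5,7-dihydroxy-3-[5-(5,7-dihydroxy-4-oxo-4H-chromen-2-yl)-2-hydroxyphenyl]-2-(4-hydroxyphenyl)-2,3-dihydro-4H-chromen-4-one
Conditions: H2 (1 atm), Pd(OH)2/C, THF/MeOH, rt
Reagents that add atoms: none
Why: Catalytic hydrogenolysis of all six aryl benzyl ethers under neutral conditions at room temperature, where the flavone C2=C3 bond, the flavanone carbonyl and the C2–O1 bond should survive and no base is present to open the flavanone ring.

Compound list
1 | 3-bromo-4-hydroxybenzaldehyde | O=Cc1ccc(O)c(Br)c1 | starting material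
2 | 4-(benzyloxy)-3-bromobenzaldehyde | O=Cc1ccc(OCc2ccccc2)c(Br)c1 | intermediate
3 | 2',4',6'-trihydroxyacetophenone | CC(=O)c1c(O)cc(O)cc1O | starting material
4 | 1-[2,4-bis(benzyloxy)-6-hydroxyphenyl]ethan-1-one | CC(=O)c1c(O)cc(OCc2ccccc2)cc1OCc1ccccc1 | intermediate
5 | (E)-1-[2,4-bis(benzyloxy)-6-hydroxyphenyl]-3-[4-(benzyloxy)-3-bromophenyl]prop-2-en-1-one | O=C(/C=C/c1ccc(OCc2ccccc2)c(Br)c1)c1c(O)cc(OCc2ccccc2)cc1OCc1ccccc1 | intermediate
6 | 5,7-bis(benzyloxy)-2-[4-(benzyloxy)-3-bromophenyl]-4H-chromen-4-one | O=c1cc(-c2ccc(OCc3ccccc3)c(Br)c2)oc2cc(OCc3ccccc3)cc(OCc3ccccc3)c12 | intermediate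
7 | 4-acetoxystyrene | CC(=O)Oc1ccc(C=C)cc1 | starting material
8 | 4-[(E)-2-{2-(benzyloxy)-5-[5,7-bis(benzyloxy)-4-oxo-4H-chromen-2-yl]phenyl}ethenyl]phenyl acetate | CC(=O)Oc1ccc(/C=C/c2cc(-c3cc(=O)c4c(OCc5ccccc5)cc(OCc5ccccc5)cc4o3)ccc2OCc2ccccc2)cc1 | intermediate (not isolated)
9 | 5,7-bis(benzyloxy)-2-{4-(benzyloxy)-3-[(E)-2-(4-hydroxyphenyl)ethenyl]phenyl}-4H-chromen-4-one | Oc1ccc(/C=C/c2cc(-c3cc(=O)c4c(OCc5ccccc5)cc(OCc5ccccc5)cc4o3)ccc2OCc2ccccc2)cc1 | intermediate
10 | 2,4,6-trihydroxybenzaldehyde | O=Cc1c(O)cc(O)cc1O | starting material
11 | 2,4-bis(benzyloxy)-6-hydroxybenzaldehyde | O=Cc1c(O)cc(OCc2ccccc2)cc1OCc1ccccc1 | intermediate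
12 | 3,5-bis(benzyloxy)-2-(hydroxymethyl)phenol | OCc1c(O)cc(OCc2ccccc2)cc1OCc1ccccc1 | intermediate
13 | 3,5-bis(benzyloxy)-6-methylidenecyclohexa-2,4-dien-1-one (o-quinone methide) | C=C1C(=O)C=C(OCc2ccccc2)C=C1OCc1ccccc1 | intermediate (not isolated)
14 | 5,7-bis(benzyloxy)-2-{4-(benzyloxy)-3-[(2R,3S)-5,7-bis(benzyloxy)-2-(4-hydroxyphenyl)-3,4-dihydro-2H-chromen-3-yl]phenyl}-4H-chromen-4-one (2,3-trans) | C1c2c(OCc3ccccc3)cc(OCc3ccccc3)cc2O[C@@H](c2ccc(O)cc2)[C@@H]1c1cc(-c2cc(=O)c3c(OCc4ccccc4)cc(OCc4ccccc4)cc3o2)ccc1OCc1ccccc1 | intermediate
15 | 5,7-bis(benzyloxy)-2-{4-(benzyloxy)-3-[(2R,3S)-5,7-bis(benzyloxy)-2-[4-(benzyloxy)phenyl]-3,4-dihydro-2H-chromen-3-yl]phenyl}-4H-chromen-4-one (2,3-trans) | C1c2c(OCc3ccccc3)cc(OCc3ccccc3)cc2O[C@@H](c2ccc(OCc3ccccc3)cc2)[C@@H]1c1cc(-c2cc(=O)c3c(OCc4ccccc4)cc(OCc4ccccc4)cc3o2)ccc1OCc1ccccc1 | intermediate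
16 | 4-hydroxy derivative of 15 (flavan-4-ol; C2 and C3 arranged as in 15, C4 either epimer, 3,4-trans expected to predominate) | OC1c2c(OCc3ccccc3)cc(OCc3ccccc3)cc2O[C@@H](c2ccc(OCc3ccccc3)cc2)[C@@H]1c1cc(-c2cc(=O)c3c(OCc4ccccc4)cc(OCc4ccccc4)cc3o2)ccc1OCc1ccccc1 | intermediate
17 | (2R,3S)-5,7-bis(benzyloxy)-2-[4-(benzyloxy)phenyl]-3-{2-(benzyloxy)-5-[5,7-bis(benzyloxy)-4-oxo-4H-chromen-2-yl]phenyl}-2,3-dihydro-4H-chromen-4-one (2,3-trans) | O=C1c2c(OCc3ccccc3)cc(OCc3ccccc3)cc2O[C@@H](c2ccc(OCc3ccccc3)cc2)[C@@H]1c1cc(-c2cc(=O)c3c(OCc4ccccc4)cc(OCc4ccccc4)cc3o2)ccc1OCc1ccccc1 | intermediate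
18 | CNP0324936.1, (2R,3S)-5,7-dihydroxy-3-[5-(5,7-dihydroxy-4-oxo-4H-chromen-2-yl)-2-hydroxyphenyl]-2-(4-hydroxyphenyl)-2,3-dihydro-4H-chromen-4-one (2,3-trans) | O=C1c2c(O)cc(O)cc2O[C@@H](c2ccc(O)cc2)[C@@H]1c1cc(-c2cc(=O)c3c(O)cc(O)cc3o2)ccc1O | target

Total step count: 12. Longest linear sequence: 9 steps (1 or 2, then 3, 4, 5, 8, 9, 10, 11, 12).

Steps most likely to fail

1. Step 8 (Proposed new method). Facial discrimination may be poor, because the catalyst's only handle on the alkene is a phenol para to it and the easily formed methide may also react without the catalyst. The methide may further be consumed by Friedel–Crafts benzylation of the electron-rich A rings of 12 and 14, and the basic chromone carbonyl may tie up the acid. The fallback uses known chemistry and sets out from 9 and 12. The same two bonds are made without asymmetric induction by the long-established thermal hetero-Diels–Alder reaction of an o-quinone methide with an electron-rich styrene (toluene, 110 °C, no acid, 12 fed slowly into excess 9, which is recovered). This should give the trans-flavan as a racemate, that is 14 together with its mirror image, the (2S,3R)-flavan F1. The enantiomers are separated by preparative chromatography on a chiral stationary phase, and the route is rejoined at 14.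

2. Step 10. After hydride loss the C4 cation may lose the C3 proton instead of taking up water, and a second hydride abstraction would then flatten C2 and C3 into a flavylium-type cation. The acid-labile alcohol may also re-ionise during isolation. The fallback sets out from 15 and changes both the trap and the second oxidation. DDQ in homogeneous CH2Cl2/MeOH (known benzylic alkoxylation of 5,7-dioxygenated flavans) should give the chromatographable 4-methoxyflavan F2. A second DDQ oxidation in wet CH2Cl2 abstracts the hydride α to the methoxy group, as in the oxidative cleavage of electron-rich benzylic ethers, and hydrolysis of the oxocarbenium ion gives ketone 17 directly. In that second stage, loss of the C3 proton would only give an enol ether that still hydrolyses to 17, with C3 returning to the trans arrangement under the control of C2. The route is rejoined at 17, bypassing 16 and step 11.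

3. Step 12. Six-fold hydrogenolysis may over-reduce (saturation of the flavone C2=C3 bond, hydrogenolysis of the benzylic C2–O1 bond of the flavanone) or stall at poorly soluble, partly debenzylated stages. The fallback sets out from 17 and replaces reduction by Lewis-acid ether cleavage: BCl3 with pentamethylbenzene as benzyl-cation scavenger, CH2Cl2, −78 °C, a known non-reductive debenzylation of aryl benzyl ethers. It gives 18 directly and makes no new compound (F0).

Further compounds
F1 | step 8 | (2S,3R)-flavan, mirror image of 14 | C1c2c(OCc3ccccc3)cc(OCc3ccccc3)cc2O[C@H](c2ccc(O)cc2)[C@H]1c1cc(-c2cc(=O)c3c(OCc4ccccc4)cc(OCc4ccccc4)cc3o2)ccc1OCc1ccccc1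
F2 | step 10 | 4-methoxy derivative of 15 (4-methoxyflavan; C2 and C3 arranged as in 15, C4 either epimer) | COC1c2c(OCc3ccccc3)cc(OCc3ccccc3)cc2O[C@@H](c2ccc(OCc3ccccc3)cc2)[C@@H]1c1cc(-c2cc(=O)c3c(OCc4ccccc4)cc(OCc4ccccc4)cc3o2)ccc1OCc1ccccc1
F0 | step 12 | none | none
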